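The vessel is closed and stirred at constant temperature; D and Z go in, and J is wanted.

| flask | D | Z | remark | time |
|---|---|---|---|---|
| gamma | 0.086 M | 0.12 M | run made earlier |  |
| flask | 0.086 M | 0.0817 M |  | 15 min |

gamma run (percent of the D charged): time / s: J / % = 12.0: 1.9; 30.0: 7.1; 60.0: 14.0; 90.0: 16.9

(each reading ± 0.3 percentage points)

* when, up to 15 min, the flask holds most J
* the amount of J, in percent of the D charged, at that time
* the first time at which J reaches 12%, in the same percent, in min

- the earlier runs were read with a standard deviation of 0.3 percentage points

Two of us argued over the gamma run with one quantity, the exchange rate E, the moles of Z charged per mole of D charged, E = 0.950 in the flask against 1.40 in gamma. Dividing a percent of D by E gives what it costs in percent of Z's own charge, at one Z each. So the last gamma reading, 16.9%, would have cost 12.1% of Z if each J took one Z. In the flask, with E below one, that condition would make Z the limiting reagent by charge.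

Interpolating gamma puts J at 12% near 0.855 min. Stretched by the ratio of the Z charges, my interpolated time becomes 1.26 min. The forecast, which stretches gamma's timescale “if the steps are first order in Z”, reads 1.3 min for the first time, with a top of 17% at 3 min.

I held the opposite view: Z merely takes D aside, so a smaller E brings J sooner and higher. My own commitment was a first time below 0.855 min and a top above 16.9%. Gamma had gained 2.9 points in its last 30.0 s, ten times the scatter of a reading, so I did not read a stall there.

The flask reaches 12% at 0.684 min, sooner than gamma's interpolated time, and tops out at 24.6% at 4.40 min.

    D ⇌ L (K = 8.60, k = 0.0409 s⁻¹)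
    L → J (k = 0.0146 s⁻¹)
    D + Z ⇌ X (K = 35.0 M⁻¹, k = 0.386 M⁻¹ s⁻¹)
    J ⇌ G (K = 1.50, k = 0.0335 s⁻¹)
    J → Q (k = 0.00365 s⁻¹)

At 1.50 min the flask holds X at 24.6% of D, which divided by E is 25.9% of Z, one Z in each X, and free Z stands at 74.1%. The forecast's height of 17% comes close to the top of a neighbour flask, the same but charged with 0.33 M of Z, or 3.84 equiv, whose top is 17.5%. In that neighbour flask X at 15.0 min is 11.1% of D, which costs 2.89% of Z, and Z stands at 97.1%.

The runs come from a simulation with constants of no real substance; noise was put on by code.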